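Everything rests on cutting the bond between C4 of the syringyl ring and C6 of the 3,7-dioxabicyclo[3.3.0]octane core. C6 carries O7, so it is a masked oxocarbenium carbon. 2,6-Dimethoxyphenol has both ortho positions blocked and attacks through the carbon para to its OH. The precursor is an open-chain 1-aryl-2,3-bis(hydroxymethyl)-4,4-dimethoxybutan-1-ol in which, of the four core stereocentres, only C1 and C5 are set. One Sc(OTf)3-catalysed operation closes both tetrahydrofuran rings, joins the phenol on the convex face of the bicycle and sets C2 and C6. A tosylate on the guaiacyl oxygen keeps the labile cis-dihydrobenzofuran C2–O bond from ionising meanwhile.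

Key step: step 8

Reading of the target and locants: core atoms follow 3,7-dioxabicyclo[3.3.0]octane numbering (C1, C2 bearing the benzofuranyl group, O3, C4, C5, C6 bearing the syringyl group, O7, C8; ring A = C1-C2-O3-C4-C5, ring B = C5-C6-O7-C8-C1) with C1 R, C2 S, C5 R, C6 S and both aryl groups exo; Bf-2 and Bf-3 are the dihydrobenzofuran centres, (2S,3S), that is aryl and CH2OH cis.

Assumption: the (R)-tert-leucinate rhodium catalyst is taken to deliver the (2S)-configured cis-dihydrobenzofuran; if the sense of induction is the opposite, the mirror-image catalyst is used with no other change.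

Step 1
Reactants: 1 vanillyl alcohol
Product: 2 4-(hydroxymethyl)-2-methoxyphenyl 4-methylbenzenesulfonate
Conditions: TsCl, K2CO3, acetone, 0 °C to rt
Reagents that add atoms: p-toluenesulfonyl chloride, Cc1ccc(cc1)S(=O)(=O)Cl
Why: Chemoselective O-sulfonylation, in which only the phenol is deprotonated by carbonate and reacts with TsCl while the benzylic alcohol stays free; no stereocentre is formed.

Step 2
Reactants: 2 4-(hydroxymethyl)-2-methoxyphenyl 4-methylbenzenesulfonate; 3 5-iodovanillin
Product: 4 4-[(4-formyl-2-iodo-6-methoxyphenoxy)methyl]-2-methoxyphenyl 4-methylbenzenesulfonate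
Conditions: PPh3, DIAD, THF, 0 °C to rt
Reagents that add atoms: none
Why: Mitsunobu etherification, in which the acidic phenol 3 displaces the oxyphosphonium salt of the primary benzylic alcohol by SN2 without touching aldehyde, iodide or sulfonate.

Step 3
Reactants: 4 aryl iodide; 5 ethyl diazoacetate
Product: 6 ethyl 2-diazo-2-[5-formyl-3-methoxy-2-({3-methoxy-4-(tosyloxy)phenyl}methoxy)phenyl]acetate
Conditions: Pd(PPh3)4 (5 mol %), Ag2CO3 (0.5 equiv), Et3N, toluene, rt
Reagents that add atoms: none
Why: Palladium-catalysed cross-coupling of an aryl iodide with a diazoacetate with retention of the diazo group (oxidative addition into C–I, silver-assisted palladation of the diazo carbon, reductive elimination), under which the aryl sulfonate and the aldehyde are inert at room temperature.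

Step 4
Reactants: 6 aryl diazoacetate
Product: 7 ethyl (2S,3R)-5-formyl-7-methoxy-2-[3-methoxy-4-(tosyloxy)phenyl]-2,3-dihydro-1-benzofuran-3-carboxylate (2,3-cis)
Conditions: dirhodium tetrakis[N-phthaloyl-(R)-tert-leucinate], Rh2(R-PTTL)4 (1 mol %), toluene, −60 °C, slow addition of 6 (final 0.01 M)
Reagents that add atoms: none
Why: Enantioselective intramolecular 1,5 C–H insertion of a donor/acceptor rhodium carbenoid into the benzylic ether C–H bond, in which the concerted insertion closes the five-membered ring with aryl and ester cis and the chiral carboxylate pocket picks one enantiotopic benzylic hydrogen, so that Bf-2 and Bf-3 are set together by the catalyst, while dilution and low temperature keep bimolecular capture of the carbenoid by the aldehyde behind the intramolecular path.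

Step 5
Reactants: 8 methyl 4-oxobutanoate
Product: 10 (4R)-4-(dimethoxymethyl)oxolan-2-one, via hydroxy aldehyde 9 (not isolated)
Conditions: aq. HCHO, (S)-2-[diphenyl(trimethylsilyloxy)methyl]pyrrolidine (10 mol %), pH 7 phosphate buffer, toluene, rt; then HC(OMe)3, CSA (cat.), MeOH, rt
Reagents that add atoms: formaldehyde, C=O; trimethyl orthoformate, COC(OC)OC
Why: Enamine-catalysed asymmetric α-hydroxymethylation of an aldehyde, in which the diphenyl(silyloxy)methyl group shields one face of the E-enamine so that formaldehyde adds to the open face and sets core C5 as R, and the immediate acid-catalysed acetalisation and lactonisation removes the acidic α-formyl hydrogen before it can racemise.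

Step 6
Reactants: 10 (4R)-4-(dimethoxymethyl)oxolan-2-one; 7 cis ester aldehyde
Product: 12 trans aldol lactone (3S,4R in the lactone; both carbinol epimers), via lithium enolate 11 (not isolated)
Conditions: LDA (LiN(iPr)2, 1.05 equiv), THF, −78 °C; 7, −78 °C, 15 min; AcOH, −78 °C
Reagents that add atoms: none
Why: Lithium enolate aldol addition, in which the aldehyde approaches the lactone enolate anti to the dimethoxymethyl group and so sets core C1 trans to the C5 substituent (the relationship the cis-fused bicycle needs once the lactone is opened), the carbinol centre C2 forms as a mixture that step 8 erases, and fast addition with a cold acid quench outruns deprotonation at the epimerisable Bf-3.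

Step 7
Reactants: 12 trans aldol lactone
Product: 13 open-chain tetraol acetal (core C1 R and C5 R; Bf 2S,3S; both C2 carbinol epimers)
Conditions: LiAlH4, THF, 0 °C; Na2SO4·10H2O
Reagents that add atoms: none
Why: Exhaustive hydride reduction of lactone and ester, to which the aryl sulfonate and the acetal are inert and in which the cis ester is reduced faster than it is enolised, so that Bf-3 keeps its geometry (the descriptor changes from R to S only by priority) and no new stereocentre arises.

Step 8
Reactants: 13 open-chain tetraol acetal; 14 2,6-dimethoxyphenol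
Product: 16 tosylate of the target (all six stereocentres in place), via bicyclic methyl acetal 15 (not isolated)
Conditions: Sc(OTf)3 (10 mol %), CaSO4, MeCN–CH2Cl2, 0 °C; then 14 (3 equiv), −30 to 0 °C; Et3N
Reagents that add atoms: none
Why: Sc(OTf)3 ionises the two acid-labile carbons of 13 in turn, the C8 hydroxyl (O7) adding to the C6 methoxycarbenium ion and the C4 hydroxyl (O3) adding to the C2 benzylic cation, which the para ring oxygen of the benzofuran stabilises, to give 15. Loss of the second methanol from 15 gives the bicyclic C6=O7 oxocarbenium ion, which 14 attacks with its C4; any O-aryl acetal formed first re-ionises and drains to the C-aryl product, and rearomatisation returns the proton, so the acid stays catalytic. The closest known reactions are the acid-catalysed Friedel–Crafts arylation of furofuran lactols of the samin type with phenols, the Sc(OTf)3-catalysed O-to-C aryl glycosylation and the cyclodehydration of 1-aryl-1,4-diols. Ring B and ring A both close in the 5-exo-trig mode (oxygen onto a cationic sp2 carbon whose pi partner lies outside the new ring), and the only other five-membered option, the C2 hydroxyl on C6, is a reversible acetal exchange that drains away as C2 ionises. C2 is set by C1, the cation closing with its aryl group anti to the C8 arm (exo), and C6 is set by the cis-fused bicycle, whose folded shape leaves only the convex face open, so the syringyl group ends up exo and cis to H5. The step needs para attack (the ortho positions of 14 carry OMe, C3 and C5 are flanked by OMe, C4 is unhindered and para to the free OH), no arylation at C2 (14 is added only after ring A is closed, when any C2 cation recloses intramolecularly and the exo aryl group cannot reach C6), kinetic control (low temperature and amine quench, since acid equilibration would feed the endo epimers) and an untouched cis-dihydrobenzofuran (the electron-withdrawing tosylate denies a Bf-2 cation the para oxygen lone pair).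

Step 9
Reactants: 16 tosylate of the target
Product: 17 target CNP0126146.1
Conditions: sodium naphthalenide (NaC10H8, stock solution in THF, added until the green colour persists), THF, −78 °C, 10 min; AcOH, −78 °C
Reagents that add atoms: none
Why: Reductive S–O scission of an aryl sulfonate by single-electron transfer, in which the tosyl arene is by far the best electron acceptor in 16, two electrons release sulfinate and phenoxide within minutes at −78 °C where the electron-rich benzylic ethers are not reduced, and protonation with AcOH before warming keeps the phenoxide from opening the cis ring through a quinone methide, so no stereocentre is touched.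

Compound list
1 | vanillyl alcohol, 4-(hydroxymethyl)-2-methoxyphenol | COc1cc(CO)ccc1O | starting material
2 | 4-(hydroxymethyl)-2-methoxyphenyl 4-methylbenzenesulfonate | COc1cc(CO)ccc1OS(=O)(=O)c1ccc(C)cc1 | intermediate
3 | 5-iodovanillin, 4-hydroxy-3-iodo-5-methoxybenzaldehyde | COc1cc(C=O)cc(I)c1O | starting material
4 | 4-[(4-formyl-2-iodo-6-methoxyphenoxy)methyl]-2-methoxyphenyl 4-methylbenzenesulfonate | COc1cc(C=O)cc(I)c1OCc1ccc(OS(=O)(=O)c2ccc(C)cc2)c(OC)c1 | intermediate
5 | ethyl diazoacetate | CCOC(=O)C=[N+]=[N-] | starting material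
6 | ethyl 2-diazo-2-[5-formyl-3-methoxy-2-({3-methoxy-4-(tosyloxy)phenyl}methoxy)phenyl]acetate | CCOC(=O)C(=[N+]=[N-])c1cc(C=O)cc(OC)c1OCc1ccc(OS(=O)(=O)c2ccc(C)cc2)c(OC)c1 | intermediate
7 | ethyl (2S,3R)-5-formyl-7-methoxy-2-[3-methoxy-4-(tosyloxy)phenyl]-2,3-dihydro-1-benzofuran-3-carboxylate, aryl and ester cis | COc1cc([C@H]2Oc3c(OC)cc(C=O)cc3[C@H]2C(=O)OCC)ccc1OS(=O)(=O)c1ccc(C)cc1 | intermediate
8 | methyl 4-oxobutanoate | COC(=O)CCC=O | starting material
9 | methyl (3R)-3-formyl-4-hydroxybutanoate | COC(=O)C[C@H](CO)C=O | intermediate
10 | (4R)-4-(dimethoxymethyl)oxolan-2-one | COC(OC)[C@H]1COC(=O)C1 | intermediate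
11 | lithium enolate of 10 | COC(OC)[C@H]1COC([O-])=C1.[Li+] | intermediate
12 | ethyl (2S,3R)-5-{[(3S,4R)-4-(dimethoxymethyl)-2-oxooxolan-3-yl](hydroxy)methyl}-7-methoxy-2-[3-methoxy-4-(tosyloxy)phenyl]-2,3-dihydro-1-benzofuran-3-carboxylate, lactone substituents trans, carbinol centre as both epimers | COc1cc([C@H]2Oc3c(OC)cc(C(O)[C@H]4C(=O)OC[C@@H]4C(OC)OC)cc3[C@H]2C(=O)OCC)ccc1OS(=O)(=O)c1ccc(C)cc1 | intermediate
13 | 4-[(2S,3S)-5-{(2R,3R)-1-hydroxy-2,3-bis(hydroxymethyl)-4,4-dimethoxybutyl}-3-(hydroxymethyl)-7-methoxy-2,3-dihydro-1-benzofuran-2-yl]-2-methoxyphenyl 4-methylbenzenesulfonate, carbinol centre as both epimers | COc1cc([C@H]2Oc3c(OC)cc(C(O)[C@@H](CO)[C@H](CO)C(OC)OC)cc3[C@H]2CO)ccc1OS(=O)(=O)c1ccc(C)cc1 | intermediate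
14 | 2,6-dimethoxyphenol | COc1cccc(OC)c1O | starting material
15 | bicyclic methyl acetal: 6-methoxy-3,7-dioxabicyclo[3.3.0]octane with C1 R, C2 S (exo benzofuranyl), C5 R, both C6 anomers; cis-(2S,3S)-dihydrobenzofuran with free CH2OH and guaiacyl tosylate | COc1cc([C@H]2Oc3c(OC)cc([C@H]4OC[C@H]5[C@@H]4COC5OC)cc3[C@H]2CO)ccc1OS(=O)(=O)c1ccc(C)cc1 | intermediate
16 | 4-[(2S,3S)-5-{(1S,3aR,4S,6aR)-4-(4-hydroxy-3,5-dimethoxyphenyl)tetrahydro-1H,3H-furo[3,4-c]furan-1-yl}-3-(hydroxymethyl)-7-methoxy-2,3-dihydro-1-benzofuran-2-yl]-2-methoxyphenyl 4-methylbenzenesulfonate | COc1cc([C@H]2Oc3c(OC)cc([C@H]4OC[C@H]5[C@@H]4CO[C@@H]5c4cc(OC)c(O)c(OC)c4)cc3[C@H]2CO)ccc1OS(=O)(=O)c1ccc(C)cc1 | intermediate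
17 | 4-[(1S,3aR,4S,6aR)-4-{(2S,3S)-2-(4-hydroxy-3-methoxyphenyl)-3-(hydroxymethyl)-7-methoxy-2,3-dihydro-1-benzofuran-5-yl}tetrahydro-1H,3H-furo[3,4-c]furan-1-yl]-2,6-dimethoxyphenol | COc1cc([C@H]2Oc3c(OC)cc([C@H]4OC[C@H]5[C@@H]4CO[C@@H]5c4cc(OC)c(O)c(OC)c4)cc3[C@H]2CO)ccc1O | target

Total step count: 9. Longest linear sequence: 8 (steps 1, 2, 3, 4, 6, 7, 8, 9); step 5 is the side branch.

Steps most likely to fail

Step 8. The phenol may attack through C3 instead of C4. It may intercept the C2 benzylic cation. Acid equilibration may also erode the exo geometry at C2 and C6. The fallback sets out from 13 and comes back at 16; it makes the bond by carbonyl addition of an aryl-metal, so that a halogen fixes the ring position. 13 is closed with Sc(OTf)3 in wet MeCN to the bicyclic lactol F1. Commercial 4-bromo-2,6-dimethoxyphenol is deprotonated with MeMgCl and converted with Mg and LiCl into the doubly magnesiated phenol F2. F2 adds to the open hydroxy aldehyde form of F1, whose two hydroxyl groups are first deprotonated with MeMgCl, to give the benzylic alcohol F3. PPTS in CH2Cl2 at 0 °C then ionises only this p-hydroxybenzylic alcohol, and O7 closes ring B on the exo face to give 16.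

Step 9. Benzylic C–O bonds may be cleaved by over-reduction. If the phenoxide survives into warming, it may open the ring and epimerise Bf-2. The fallback sets out from 16 and comes back at 17; it breaks the C–O bond of the sulfonate instead of the S–O bond. Miyaura borylation of the aryl tosylate (Pd(OAc)2, CM-phos, B2pin2, KOAc, dioxane, heat) gives the aryl pinacol boronate F4, in which the boron is still electron-withdrawing. Oxidation with trimethylamine N-oxide in THF at rt then puts the oxygen back under neutral conditions and gives 17 without any phenoxide stage.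

Step 6. Proton transfer from Bf-3 to the enolate or the aldolate may epimerise the cis ester or expel the aryloxide by β-elimination. The fallback sets out from 7 and comes back at 13; it removes the acidic hydrogen before the basic step. LiAlH4 reduces 7 to the cis diol F5, and MnO2 re-oxidises only the benzylic alcohol to the hydroxy aldehyde F6. Two equivalents of enolate 11, one of which is spent on the free hydroxyl, then give the aldol lactone F7, and LiAlH4 reduces F7 to 13.

Further compounds
F1 | step 8 | bicyclic lactol (15 with OH in place of the C6 methoxy group, both anomers) | COc1cc([C@H]2Oc3c(OC)cc([C@H]4OC[C@H]5[C@@H]4COC5O)cc3[C@H]2CO)ccc1OS(=O)(=O)c1ccc(C)cc1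
F2 | step 8 | doubly magnesiated phenol, chloromagnesium 4-(bromomagnesio)-2,6-dimethoxyphenolate | COc1cc([Mg]Br)cc(OC)c1O[Mg]Cl
F3 | step 8 | benzylic alcohol: ring A tetrahydrofuran with C2 S, C1 R (CH2OH), C5 R bearing CH(OH)(4-hydroxy-3,5-dimethoxyphenyl), both carbinol epimers | COc1cc([C@H]2Oc3c(OC)cc([C@H]4OC[C@H](C(O)c5cc(OC)c(O)c(OC)c5)[C@@H]4CO)cc3[C@H]2CO)ccc1OS(=O)(=O)c1ccc(C)cc1
F4 | step 9 | aryl pinacol boronate (16 with Bpin in place of OTs) | COc1cc([C@H]2Oc3c(OC)cc([C@H]4OC[C@H]5[C@@H]4CO[C@@H]5c4cc(OC)c(O)c(OC)c4)cc3[C@H]2CO)ccc1B1OC(C)(C)C(C)(C)O1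
F5 | step 6 | cis diol, 4-[(2S,3S)-3,5-bis(hydroxymethyl)-7-methoxy-2,3-dihydro-1-benzofuran-2-yl]-2-methoxyphenyl tosylate | COc1cc([C@H]2Oc3c(OC)cc(CO)cc3[C@H]2CO)ccc1OS(=O)(=O)c1ccc(C)cc1
F6 | step 6 | hydroxy aldehyde, 4-[(2S,3S)-5-formyl-3-(hydroxymethyl)-7-methoxy-2,3-dihydro-1-benzofuran-2-yl]-2-methoxyphenyl tosylate | COc1cc([C@H]2Oc3c(OC)cc(C=O)cc3[C@H]2CO)ccc1OS(=O)(=O)c1ccc(C)cc1
F7 | step 6 | aldol lactone (12 with CH2OH in place of the ethyl ester, both carbinol epimers) | COc1cc([C@H]2Oc3c(OC)cc(C(O)[C@H]4C(=O)OC[C@@H]4C(OC)OC)cc3[C@H]2CO)ccc1OS(=O)(=O)c1ccc(C)cc1
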